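The constants are invented; no experiment stands behind them.

Count turnovers against catalyst losses before anything else.

substrate 20 mM; reagent 14.0 mM (fed, over 15 min); free catalyst 0.40 mM; time 40 h

    substrate + free catalyst ⇌ free catalyst + open intermediate (K1 = 0.22, k1 = 810 M⁻¹ min⁻¹)
    free catalyst + open intermediate ⇌ catalyst intermediate (K2 = 380 M⁻¹, k2 = 3400 M⁻¹ min⁻¹)
    reagent + catalyst intermediate → free catalyst + target (k3 = 64 M⁻¹ min⁻¹)
    free catalyst + target → spent catalyst (k4 = 0.51 M⁻¹ min⁻¹)
    substrate ⇌ dormant form (K5 = 3.0, k5 = 0.015 min⁻¹)

- what has gone from substrate into another species counts as reacted, even if it can come back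
- run time (flask): 40 h

1. part of the substrate gone at 40 h
2. the target standing at 40 h, as a percentage of the substrate charged
3. the open intermediate standing at 40 h, as a percentage of the substrate charged

We keep the books on the reagent, the limiting reagent by charge: its 14.0 mM allows target up to 70.0% of the substrate charged. Each turnover uses one reagent, and each free catalyst that meets target leaves the round, so the first entry is what the catalyst can pay for.

Release from catalyst intermediate, 8.95 min⁻¹, is faster than the reagent step at full charge, 0.896 min⁻¹, so we hold binding at equilibrium. The substrate and dormant form relax with a half-life of 0.578 h, short against 40 h, so as an approximation we give the open intermediate its equilibrium share f of the unconverted pool, 5.21%.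

Free catalyst then cancels, and turnovers per catalyst lost equal E·c(pool)·c(reagent)/c(target). Here E is 2.49 mM⁻¹, the exchange rate: reagent-step constant times binding constant times f, over the loss-step constant.

Summing over x of reagent used, with charges a of substrate and b of reagent, gives the catalyst bill: [a ln(1 − x/a) − b ln(1 − x/b)]/[(a − b)E]. At x = 11.2 mM the bill is 0.410 mM, close to the 0.40 mM charged, so our books close there.

The entries are 2.80 mM of reagent unused and 0.40 mM of target taken into spent catalyst. That leaves target at 54.0%, conversion at 89.6% and open intermediate at 2.29%.

The forecast, stepped by hand, stands slightly higher on target than we do: 89.8%, 55% and 2.2%, “leaving about 2.6 mM reagent unused”.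

The simulation gives 89.4%, 53.5% and 2.28%.

In this flask at 40.0 h, the forward half-life of substrate by the catalysed opening is 72 d, far longer than the 40 h run, with >99.9% of the catalyst as spent catalyst and 21% of the reagent left. At E, the target standing plus the catalyst charge bills 0.392 mM, beside 0.40 mM charged.

For the neighbour flask with 0.24 mM of free catalyst, we try 9.80 mM of reagent used; the same E bills 0.227 mM for it, beside that charge, which gives 30.0% of the reagent left and target at 47.8%. That flask gave 30% and 47.9%.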